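**Assumption:** the target has no stereocentre and no C=C, so no stereocontrol is needed; the carbinol centre made in step 2 is racemic and is erased in step 4.

## Retrosynthetic overview

1. Target 12 ⇒ hexacosanoic acid 10 + benzyl alcohol 11 (ester C–O bond, made last so that no benzyl group meets H2/Pd).
2. Acid 10 ⇒ tert-butyl hexacosanoate 9 ⇒ (E)-enoate 8 ⇒ mesylate 7 ⇒ β-hydroxy ester 6 (hydrogenation, E1cB dehydration).
3. Key C2–C3 bond: 6 ⇒ tetracosanal 2 (C24) + lithium enolate of tert-butyl acetate 3 (C2), an intermolecular aldol addition; 2 comes from 1-tetracosanol 1.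
4. No ring is formed; the only ring (phenyl) is bought in benzyl alcohol.

## Route

Step 1
Reactants: 1 1-tetracosanol
Product: 2 tetracosanal
Conditions: IBX (2 equiv), EtOAc, 80 °C; filter hot
Reagents that add atoms: none
Why: IBX oxidation (hypervalent iodine) stops at the aldehyde, and hot EtOAc dissolves the waxy alcohol while IBX and its reduced form stay insoluble and are filtered off.

Step 2
Reactants: 2 tetracosanal; 3 tert-butyl acetate
Product: 6 tert-butyl 3-hydroxyhexacosanoate (racemic), via lithium enolate of tert-butyl acetate 4 (not isolated), via lithium aldolate 5 (not isolated)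
Conditions: LDA (commercial solution, 1.3 equiv), THF, −78 °C; then 2 in THF, −78 → 0 °C; AcOH quench
Reagents that add atoms: none
Why: Directed aldol addition of a preformed ester enolate that does not self-condense and is stable to 0 °C, so the poorly soluble aldehyde reacts as the mixture warms; the new C3 centre is racemic, which does not matter because it is removed in step 4.

Step 3
Reactants: 6 tert-butyl 3-hydroxyhexacosanoate
Product: 7 tert-butyl 3-(methylsulfonyloxy)hexacosanoate (racemic, used crude)
Conditions: MsCl, Et3N, CH2Cl2, 0 °C → rt
Reagents that add atoms: methanesulfonyl chloride, CS(=O)(=O)Cl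
Why: Mesylation turns the secondary hydroxyl into a leaving group under mild base that leaves the tert-butyl ester untouched; any early elimination only anticipates step 4.

Step 4
Reactants: 7 tert-butyl 3-(methylsulfonyloxy)hexacosanoate
Product: 8 tert-butyl (E)-hexacos-2-enoate
Conditions: DBU, CH2Cl2, rt
Reagents that add atoms: none
Why: E1cB β-elimination through the ester α-anion gives the conjugated (E)-enoate and erases the C3 stereocentre; any Z or β,γ isomer converges in step 5.

Step 5
Reactants: 8 tert-butyl (E)-hexacos-2-enoate
Product: 9 tert-butyl hexacosanoate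
Conditions: H2 (1 atm), 10% Pd/C, EtOAc, rt
Reagents that add atoms: none
Why: Heterogeneous catalytic hydrogenation saturates the disubstituted alkene, and a tert-butyl ester is inert to H2/Pd.

Step 6
Reactants: 9 tert-butyl hexacosanoate
Product: 10 hexacosanoic acid
Conditions: TFA/CH2Cl2 (1:2), rt
Reagents that add atoms: none
Why: Acidolysis of the tert-butyl ester (loss of isobutene) frees the acid without base or water, and the saturated chain has nothing else that reacts.

Step 7
Reactants: 10 hexacosanoic acid; 11 benzyl alcohol
Product: 12 benzyl hexacosanoate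
Conditions: BnOH (3 equiv), TsOH·H2O (5 mol%), toluene, reflux, Dean–Stark
Reagents that add atoms: none
Why: Fischer esterification driven to completion by azeotropic removal of water; boiling toluene dissolves the C26 acid and the waxy ester crystallises away from excess benzyl alcohol.

## Compound list

1 | 1-tetracosanol | CCCCCCCCCCCCCCCCCCCCCCCCO | starting material
2 | tetracosanal | CCCCCCCCCCCCCCCCCCCCCCCC=O | intermediate
3 | tert-butyl acetate | CC(=O)OC(C)(C)C | starting material
4 | lithium enolate of tert-butyl acetate (lithium 1-tert-butoxyethen-1-olate) | C=C(O[Li])OC(C)(C)C | intermediate (not isolated)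
5 | lithium aldolate (lithium 1-tert-butoxy-1-oxohexacosan-3-olate, racemic) | CCCCCCCCCCCCCCCCCCCCCCCC(O[Li])CC(=O)OC(C)(C)C | intermediate (not isolated)
6 | tert-butyl 3-hydroxyhexacosanoate (racemic) | CCCCCCCCCCCCCCCCCCCCCCCC(O)CC(=O)OC(C)(C)C | intermediate
7 | tert-butyl 3-(methylsulfonyloxy)hexacosanoate (racemic) | CCCCCCCCCCCCCCCCCCCCCCCC(OS(C)(=O)=O)CC(=O)OC(C)(C)C | intermediate
8 | tert-butyl (E)-hexacos-2-enoate | CCCCCCCCCCCCCCCCCCCCCCC/C=C/C(=O)OC(C)(C)C | intermediate
9 | tert-butyl hexacosanoate | CCCCCCCCCCCCCCCCCCCCCCCCCC(=O)OC(C)(C)C | intermediate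
10 | hexacosanoic acid | CCCCCCCCCCCCCCCCCCCCCCCCCC(=O)O | intermediate
11 | benzyl alcohol | OCc1ccccc1 | starting material
12 | benzyl hexacosanoate | CCCCCCCCCCCCCCCCCCCCCCCCCC(=O)OCc1ccccc1 | target

## Totals and risks

Total step count: 7. Longest linear sequence: 7 steps (1 → 12).

**Step 2 (aldol addition).** Tetracosanal is barely soluble in THF below about −40 °C, and the lithium aldolate can revert if warmed too long. The fallback sets out from 2 and comes back at 10. Compound 2 is condensed with malonic acid in pyridine with catalytic piperidine at 90 °C (Knoevenagel–Doebner, an aldol-type condensation of the same C24 + C2 pieces, but hot and homogeneous). The first-formed 2-tetracosylidenepropanedioic acid F1 loses CO2 in the flask to give (E)-hexacos-2-enoic acid F2. Hydrogenation of this (H2, Pd/C, THF, 40 °C) gives hexacosanoic acid 10, so steps 3–6 are skipped.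

**Step 1 (partial oxidation).** The waxy alcohol may convert incompletely, and the long-chain aldehyde is prone to air oxidation and oligomerisation on isolation. The fallback sets out from 1 and comes back at 2, reaching the aldehyde from the acid oxidation level. Compound 1 is oxidised all the way with Jones reagent (CrO3, H2SO4, acetone/THF, 40 °C) to tetracosanoic acid F3, which can also be bought. CDI in THF at 50 °C converts it to 1-tetracosanoylimidazole F4, and MeNH(OMe)·HCl then gives the Weinreb amide N-methoxy-N-methyltetracosanamide F5. Reduction with LiAlH4 (THF, 0 °C) and acidic work-up releases 2; the chelated tetrahedral intermediate prevents over-reduction.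

**Step 7 (Fischer esterification).** This is an equilibrium reaction, benzyl alcohol can self-etherify under TsOH, and excess benzyl alcohol must be separated from a wax. The fallback sets out from 10 and comes back at 12, with the carboxylate as nucleophile instead of the acid as electrophile. Compound 10 is treated with Cs2CO3 in DMF/THF at 60 °C to form cesium hexacosanoate F6, which is alkylated in the same flask with benzyl bromide (irreversible SN2 O-alkylation) to give 12.

## Further compounds

F1 | step 2 | 2-tetracosylidenepropanedioic acid | CCCCCCCCCCCCCCCCCCCCCCCC=C(C(=O)O)C(=O)O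
F2 | step 2 | (E)-hexacos-2-enoic acid | CCCCCCCCCCCCCCCCCCCCCCC/C=C/C(=O)O
F3 | step 1 | tetracosanoic acid | CCCCCCCCCCCCCCCCCCCCCCCC(=O)O
F4 | step 1 | 1-tetracosanoylimidazole | CCCCCCCCCCCCCCCCCCCCCCCC(=O)n1ccnc1
F5 | step 1 | N-methoxy-N-methyltetracosanamide | CCCCCCCCCCCCCCCCCCCCCCCC(=O)N(C)OC
F6 | step 7 | cesium hexacosanoate | [Cs+].CCCCCCCCCCCCCCCCCCCCCCCCCC(=O)[O-]
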